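The benzene ring of the target carries oxygen on C1, C2 and C4 and the heneicosyl chain on C6; the oxygens on C2 and C4 are meta to each other and to C6, the imprint of alternating ketones in a polyketide chain, and this is what the key step exploits. The ring is opened at bond C1–C6 to a linear 3,5,7-triketo ester whose carboxyl carbon stays on C1 as a placeholder for the phenol oxygen. In one operation the key step frees this chain from a dioxinone with hot methanol and folds it by aldol condensation into the aromatic resorcylate. Its precursor is a 2,2-dimethyl-1,3-dioxin-4-one carrying a 2,4-dioxopentacosyl side chain.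

Key step: step 4

Assumption: the C21-chain intermediates are waxy and poorly soluble in cold methanol, so methanol is always used with toluene, CH2Cl2 or THF as co-solvent. Ring atoms are numbered as in the target (C1 bears the phenol oxygen or, before it, the ester carbon; C6 bears the chain). Atoms of the open chain are numbered from the ester carbon. The target has no stereocentre.

Step 1
Reactants: 1 2,2,6-trimethyl-4H-1,3-dioxin-4-one
Product: 3 2,2-dimethyl-6-(2-oxopropyl)-4H-1,3-dioxin-4-one, via lithium dienolate 2 (not isolated)
Conditions: LiN(SiMe3)2 (1.0 equiv), THF, −78 °C; AcCl (0.5 equiv), −78 °C; aq. NH4Cl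
Reagents that add atoms: acetyl chloride, CC(=O)Cl
Why: Deprotonation of the C6 methyl group of the vinylogous ester gives the cross-conjugated lithium dienolate, which acetyl chloride should acylate at its terminal carbon (vinylogous Claisen-type C-acylation); half of the dienolate serves as base for the more acidic β-keto product, so acetyl chloride is the limiting reagent.

Step 2
Reactants: 4 docosanoic acid
Product: 5 1-docosanoylimidazole
Conditions: CDI (1.1 equiv), THF, 45 °C; quick cold-water wash of a CH2Cl2 solution, crystallisation
Reagents that add atoms: 1,1'-carbonyldiimidazole, O=C(n1ccnc1)n1ccnc1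
Why: Carbonyldiimidazole activation of a carboxylic acid should give the acyl imidazolide with loss of CO2 and imidazole, and the free imidazole is washed out so that it cannot protonate the dianion of step 3.

Step 3
Reactants: 3 2,2-dimethyl-6-(2-oxopropyl)-4H-1,3-dioxin-4-one; 5 1-docosanoylimidazole
Product: 7 2,2-dimethyl-6-(2,4-dioxopentacosyl)-4H-1,3-dioxin-4-one, via dilithium dianion 6 (not isolated)
Conditions: LiN(iPr)2 (2.05 equiv per 3), THF, −78 → −40 °C; 5 (0.5 equiv per 3) in THF, −78 → −20 °C; 1 M HCl to pH 3
Reagents that add atoms: none
Why: Double deprotonation gives the dianion, whose last-formed terminal carbon is the most nucleophilic site and should attack the acyl imidazolide (Weiler-type dianion C-acylation, a crossed Claisen condensation); a twofold amount of dianion is used because the triketone-like product is deprotonated as it forms.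

Step 4
Reactants: 7 2,2-dimethyl-6-(2,4-dioxopentacosyl)-4H-1,3-dioxin-4-one
Product: 11 methyl 2,4-dihydroxy-6-heneicosylbenzoate, via acylketene 8 (not isolated), via methyl 3,5,7-trioxooctacosanoate 9 (not isolated), via aldol adduct 10 (not isolated)
Conditions: MeOH (10 equiv), PhMe, 110 °C, sealed tube; concentrate; K2CO3 (2 equiv), MeOH–CH2Cl2 1:1, rt; then HCl in MeOH to pH 1–2, rt
Reagents that add atoms: methanol, CO
Why: On heating, the dioxinone ring of 7 should undergo a retro-hetero-Diels–Alder cycloreversion that expels acetone and leaves acylketene 8, which excess methanol captures at once as the open triketo ester 9, so this reactive chain exists only in the reaction flask. Carbonate then equilibrates the enolates of 9; the C4 and C6 methylenes are the more acidic ones but can close no unstrained ring onto a ketone, whereas the C2 carbanion, stabilised by the ester and the C3 ketone, reaches the C7 ketone and gives aldol adduct 10 by a 6-exo-trig closure (allowed by Baldwin's rules in the enolexo and in the enolendo sense) that forms bond C1–C6 of the future benzene ring. Methanolic HCl then removes water from 10 and the two remaining ring ketones enolise, which makes the closure irreversible and leaves phenols on C2 and C4, the ester on C1 and the chain on C6. The closest known reaction type is the biomimetic aldol cyclisation and aromatisation of dioxinone-masked triketo esters to 6-alkylresorcylates. No stereocentre is set, since both sp3 centres of 10 become aromatic carbons. The step needs chemoselectivity for aldol closure from C2 onto C7 over Claisen closure from C6 onto the ester (an acylphloroglucinol) and over lactonisation to a 4-hydroxy-2-pyrone; the higher electrophilicity of a ketone compared with an ester, the mild base, and the excess of methanol that outruns capture of the ketene by its own enol should secure it.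

Step 5
Reactants: 11 methyl 2,4-dihydroxy-6-heneicosylbenzoate
Product: 12 methyl 6-heneicosyl-2,4-dimethoxybenzoate
Conditions: MeI (6 equiv), K2CO3 (4 equiv), DMF–THF, 40 °C
Reagents that add atoms: iodomethane, CI
Why: Williamson O-methylation of both phenoxides should go to completion with excess reagent and gentle warming, also at the C2 phenol that is hydrogen-bonded to the ester, while ester and chain are inert.

Step 6
Reactants: 12 methyl 6-heneicosyl-2,4-dimethoxybenzoate
Product: 13 (6-heneicosyl-2,4-dimethoxyphenyl)methanol
Conditions: LiAlH4 (2 equiv), THF, 0 °C → reflux; Fieser work-up (H2O, aq. NaOH)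
Reagents that add atoms: none
Why: Hydride reduction of the doubly ortho-substituted benzoate to the benzylic alcohol needs heat but meets no competing group, since aryl methyl ethers are inert to LiAlH4, and the basic work-up protects the acid-labile electron-rich benzylic alcohol.

Step 7
Reactants: 13 (6-heneicosyl-2,4-dimethoxyphenyl)methanol
Product: 14 6-heneicosyl-2,4-dimethoxybenzaldehyde
Conditions: DMP (1.3 equiv), pyridine (3 equiv), CH2Cl2, 0 °C → rt
Reagents that add atoms: none
Why: Dess–Martin oxidation should stop cleanly at the aldehyde, and pyridine buffers the acetic acid released so that the electron-rich benzylic alcohol does not ionise.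

Step 8
Reactants: 14 6-heneicosyl-2,4-dimethoxybenzaldehyde
Product: 16 6-heneicosyl-2,4-dimethoxyphenol, via aryl formate 15 (not isolated)
Conditions: mCPBA (1.3 equiv), CH2Cl2, 0 °C → rt; aq. Na2SO3/NaHCO3 wash; K2CO3 (0.2 equiv), MeOH–CH2Cl2, rt, under Ar
Reagents that add atoms: mCPBA (3-chloroperoxybenzoic acid), OOC(=O)c1cccc(Cl)c1
Why: In this Baeyer–Villiger (Dakin-type) oxidation the electron-rich 2,4-dimethoxy-6-alkylphenyl group should migrate in preference to hydride and give the aryl formate, which keeps the phenol masked until the peracid has been destroyed and is then cleaved by base-catalysed methanolysis.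

Compound list
1 | 2,2,6-trimethyl-4H-1,3-dioxin-4-one | CC1=CC(=O)OC(C)(C)O1 | starting material
2 | lithium 2,2-dimethyl-6-methylidene-6H-1,3-dioxin-4-olate (lithium dienolate of 1) | [Li+].C=C1C=C([O-])OC(C)(C)O1 | intermediate (not isolated)
3 | 2,2-dimethyl-6-(2-oxopropyl)-4H-1,3-dioxin-4-one | CC(=O)CC1=CC(=O)OC(C)(C)O1 | intermediate
4 | docosanoic acid | CCCCCCCCCCCCCCCCCCCCCC(=O)O | starting material
5 | 1-docosanoylimidazole (1-(1H-imidazol-1-yl)docosan-1-one) | CCCCCCCCCCCCCCCCCCCCCC(=O)n1ccnc1 | intermediate
6 | dilithium 2,2-dimethyl-6-(2-oxidoprop-2-en-1-ylidene)-6H-1,3-dioxin-4-olate (dianion of 3) | [Li+].[Li+].C=C([O-])C=C1C=C([O-])OC(C)(C)O1 | intermediate (not isolated)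
7 | 2,2-dimethyl-6-(2,4-dioxopentacosyl)-4H-1,3-dioxin-4-one | CCCCCCCCCCCCCCCCCCCCCC(=O)CC(=O)CC1=CC(=O)OC(C)(C)O1 | intermediate
8 | octacos-1-ene-1,3,5,7-tetrone (acylketene, O=C=CH–CO–CH2–CO–CH2–CO–C21H43) | CCCCCCCCCCCCCCCCCCCCCC(=O)CC(=O)CC(=O)C=C=O | intermediate (not isolated)
9 | methyl 3,5,7-trioxooctacosanoate | CCCCCCCCCCCCCCCCCCCCCC(=O)CC(=O)CC(=O)CC(=O)OC | intermediate (not isolated)
10 | methyl 2-heneicosyl-2-hydroxy-4,6-dioxocyclohexane-1-carboxylate (aldol adduct; mixture of stereoisomers, both sp3 centres are lost on aromatisation) | CCCCCCCCCCCCCCCCCCCCCC1(O)CC(=O)CC(=O)C1C(=O)OC | intermediate (not isolated)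
11 | methyl 2,4-dihydroxy-6-heneicosylbenzoate | CCCCCCCCCCCCCCCCCCCCCc1cc(O)cc(O)c1C(=O)OC | intermediate
12 | methyl 6-heneicosyl-2,4-dimethoxybenzoate | CCCCCCCCCCCCCCCCCCCCCc1cc(OC)cc(OC)c1C(=O)OC | intermediate
13 | (6-heneicosyl-2,4-dimethoxyphenyl)methanol | CCCCCCCCCCCCCCCCCCCCCc1cc(OC)cc(OC)c1CO | intermediate
14 | 6-heneicosyl-2,4-dimethoxybenzaldehyde | CCCCCCCCCCCCCCCCCCCCCc1cc(OC)cc(OC)c1C=O | intermediate
15 | 6-heneicosyl-2,4-dimethoxyphenyl formate | CCCCCCCCCCCCCCCCCCCCCc1cc(OC)cc(OC)c1OC=O | intermediate (not isolated)
16 | 6-n-heneicosyl-2,4-dimethoxyphenol | CCCCCCCCCCCCCCCCCCCCCc1cc(OC)cc(OC)c1O | target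

Total step count: 8. Longest linear sequence: 7 steps (steps 1, 3, 4, 5, 6, 7 and 8; step 2 is a one-step branch).

Steps most likely to fail

Step 4. The freed acylketene or the open triketo ester may lactonise through an enol oxygen to a 4-hydroxy-2-pyrone, or the chain may close by Claisen condensation, before the aldol takes place. The fallback sets out from 7 and reverses the order of events. Et3N in CH2Cl2 at room temperature should deprotonate the side-chain methylene next to the heterocycle, so that dioxinone C5 adds to the terminal ketone and the new ring aromatises while the heterocycle is still intact. This gives 5-heneicosyl-7-hydroxy-2,2-dimethyl-4H-1,3-benzodioxin-4-one F1, in which no ketene and therefore no pyrone can arise. NaOMe in MeOH–THF then opens the salicylate acetonide by transesterification with release of acetone, and the route is rejoined at 11.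

Step 3. Proton transfer from the acidic product or from the α-methylene of 5 to the dianion, together with O-acylation or double acylation, may keep the conversion low. The fallback sets out from 1 and from 4. Lithium dienolate 2, made as in step 1, is acylated with allyl 3-chloro-3-oxopropanoate to give allyl 4-(2,2-dimethyl-4-oxo-4H-1,3-dioxin-6-yl)-3-oxobutanoate F2. Acid 4 is converted with oxalyl chloride and catalytic DMF into docosanoyl chloride F3. MgCl2 and pyridine in CH2Cl2 at 0 °C (soft enolisation of the β-keto ester) should then bring about C-acylation of F2 by F3 at the carbon between ketone and ester, giving allyl 2-[(2,2-dimethyl-4-oxo-4H-1,3-dioxin-6-yl)acetyl]-3-oxotetracosanoate F4. Pd(PPh3)4 (catalytic) and morpholine in THF remove the allyl group, the free acid loses CO2, and the route is rejoined at 7.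

Step 8. Hydride may migrate in place of the aryl group, which would lead to the benzoic acid, or the electron-rich ring may be oxidised further once the phenol is set free. The fallback sets out from 11 and exchanges the carboxyl carbon for oxygen by way of a bromide. Hot aqueous KOH, followed by acidification and warming, should hydrolyse the ester and decarboxylate the resorcylic acid to 5-heneicosylbenzene-1,3-diol F5. MeI and K2CO3 in DMF give 1-heneicosyl-3,5-dimethoxybenzene F6. NBS in CH2Cl2 at 0 °C should brominate the position flanked by the chain and one methoxy group and para to the other, giving 2-bromo-1-heneicosyl-3,5-dimethoxybenzene F7. n-BuLi in THF at −78 °C gives (6-heneicosyl-2,4-dimethoxyphenyl)lithium F8, B(OMe)3 converts it into dimethyl (6-heneicosyl-2,4-dimethoxyphenyl)boronate F9, and NaOH/H2O2 oxidises the carbon–boron bond in the same flask, so that the route is rejoined at the target 16.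

Further compounds
F1 | step 4 | 5-heneicosyl-7-hydroxy-2,2-dimethyl-4H-1,3-benzodioxin-4-one | CCCCCCCCCCCCCCCCCCCCCc1cc(O)cc2OC(C)(C)OC(=O)c12
F2 | step 3 | allyl 4-(2,2-dimethyl-4-oxo-4H-1,3-dioxin-6-yl)-3-oxobutanoate | C=CCOC(=O)CC(=O)CC1=CC(=O)OC(C)(C)O1
F3 | step 3 | docosanoyl chloride | CCCCCCCCCCCCCCCCCCCCCC(=O)Cl
F4 | step 3 | allyl 2-[(2,2-dimethyl-4-oxo-4H-1,3-dioxin-6-yl)acetyl]-3-oxotetracosanoate (racemic, largely enolised) | CCCCCCCCCCCCCCCCCCCCCC(=O)C(C(=O)OCC=C)C(=O)CC1=CC(=O)OC(C)(C)O1
F5 | step 8 | 5-heneicosylbenzene-1,3-diol | CCCCCCCCCCCCCCCCCCCCCc1cc(O)cc(O)c1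
F6 | step 8 | 1-heneicosyl-3,5-dimethoxybenzene | CCCCCCCCCCCCCCCCCCCCCc1cc(OC)cc(OC)c1
F7 | step 8 | 2-bromo-1-heneicosyl-3,5-dimethoxybenzene | CCCCCCCCCCCCCCCCCCCCCc1cc(OC)cc(OC)c1Br
F8 | step 8 | (6-heneicosyl-2,4-dimethoxyphenyl)lithium | CCCCCCCCCCCCCCCCCCCCCc1cc(OC)cc(OC)c1[Li]
F9 | step 8 | dimethyl (6-heneicosyl-2,4-dimethoxyphenyl)boronate | CCCCCCCCCCCCCCCCCCCCCc1cc(OC)cc(OC)c1B(OC)OC
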